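Everything rests on the C1''–C2'' bond of the side chain. Benzylic C1'' hangs on C8 of ring A, ortho to the C8a oxygen, so O–C8a–C8–C1'' can be released from a 2-(sulfonylmethyl)phenol as an ortho-quinone methide, while C2'' is the alpha carbon of an aldehyde whose carbonyl carbon later becomes the isopropenyl carbon. In one operation a prolinol-derived enamine adds to the methide, forms C1''–C2'', sets C2'' as R and stores the product as a chroman-2-ol closed through the C8a oxygen. The precursor is a phenol with the sulfone on the future C1'', OMe at C7 and a MOM ether on the C5 oxygen; ring C is built afterwards on the freed phenol.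

Key step: step 7

Remark on the chemistry (assumption): the three starting materials and p-toluenesulfinic acid are taken as purchasable; the sense of induction of both chiral catalysts is assigned by analogy ((S)-prolinol ether gives 2''R, (S,S)-diene gives 2S) and is to be confirmed on the first batch, both catalysts being available in either hand.

**Route**

Step 1
Reactants: 1 2,4-dihydroxy-6-methoxybenzaldehyde
Product: 2 2-hydroxy-6-methoxy-4-(methoxymethoxy)benzaldehyde
Conditions: MOMCl (1.05 equiv), i-Pr2NEt, CH2Cl2, 0 °C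
Reagents that add atoms: chloromethyl methyl ether (MOMCl), COCCl
Why: Williamson-type acetal ether formation, selective because the 4-hydroxyl para to the formyl group is the more acidic and unencumbered one whereas the 2-hydroxyl is held in a hydrogen bond to the aldehyde.

Step 2
Reactants: 2 2-hydroxy-6-methoxy-4-(methoxymethoxy)benzaldehyde
Product: 3 2-(hydroxymethyl)-3-methoxy-5-(methoxymethoxy)phenol
Conditions: NaBH4, THF/MeOH, 0 °C; neutral work-up, used crude at once
Reagents that add atoms: none
Why: Borohydride reduction of an aryl aldehyde to the benzylic alcohol, with nothing else reducible in 2 and the sensitive salicyl alcohol carried on without storage.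

Step 3
Reactants: 3 2-(hydroxymethyl)-3-methoxy-5-(methoxymethoxy)phenol
Product: 4 3-methoxy-5-(methoxymethoxy)-2-[(4-methylphenyl)sulfonylmethyl]phenol
Conditions: p-TolSO2H (1.3 equiv), CH2Cl2, 0 °C → rt; crystallised, stored cold
Reagents that add atoms: p-toluenesulfinic acid, Cc1ccc(cc1)S(=O)O
Why: Acid-promoted SN1-type benzylic substitution in which the sulfinic acid ionises the benzylic alcohol to a cation stabilised by the three ring oxygens, sulfinate adds through sulfur to give the sulfone, and the MOM acetal should tolerate this weak acid in an aprotic solvent.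

Step 4
Reactants: 5 δ-valerolactone
Product: 6 5-methylhexane-1,5-diol
Conditions: MeMgBr (2.5 equiv), THF, 0 °C → rt; aq NH4Cl
Reagents that add atoms: methylmagnesium bromide, C[Mg]Br
Why: Double Grignard addition to a lactone turns the carbonyl carbon into the dimethyl carbinol and releases the ring oxygen as the primary hydroxyl.

Step 5
Reactants: 6 5-methylhexane-1,5-diol
Product: 7 5-methyl-1,5-bis(triethylsilyloxy)hexane
Conditions: TESOTf (2.4 equiv), 2,6-lutidine, CH2Cl2, −78 → 0 °C
Reagents that add atoms: triethylsilyl trifluoromethanesulfonate, CC[Si](CC)(CC)OS(=O)(=O)C(F)(F)F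
Why: Silylation with a silyl triflate and a hindered pyridine base, reactive enough to cap the tertiary as well as the primary hydroxyl.

Step 6
Reactants: 7 5-methyl-1,5-bis(triethylsilyloxy)hexane
Product: 8 5-methyl-5-(triethylsilyloxy)hexanal
Conditions: (COCl)2, DMSO, CH2Cl2, −78 → −30 °C; Et3N, −78 °C → rt
Reagents that add atoms: none
Why: Swern oxidation run directly on a silyl ether, in which the chlorosulfonium salt exchanges with the unhindered primary silyl ether and oxidises it in the usual way on adding Et3N while the hindered tertiary TES ether stays intact.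

Step 7
Reactants: 4 3-methoxy-5-(methoxymethoxy)-2-[(4-methylphenyl)sulfonylmethyl]phenol; 8 5-methyl-5-(triethylsilyloxy)hexanal
Product: 11 (3R)-5-methoxy-7-(methoxymethoxy)-3-[3-methyl-3-(triethylsilyloxy)butyl]chroman-2-ol (both anomers), via ortho-quinone methide 9 (not isolated), via open-chain hydroxy aldehyde 10 (not isolated)
Conditions: 8 (2 equiv), (S)-α,α-diphenylprolinol trimethylsilyl ether (20 mol %), Na2CO3 (2 equiv, 1 M aq), toluene, 0 °C → rt
Reagents that add atoms: water, O (re-enters on hydrolysis of the iminium ion; no net gain over 4 and 8)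
Why: Carbonate deprotonates the phenol of 4 and sulfinate leaves in a 1,4-elimination to give methide 9, while 8 condenses with the (S)-prolinol ether to an E-enamine whose nucleophilic carbon adds to the exocyclic methylene of 9 with rearomatisation as driving force; hydrolysis of the iminium ion gives 10 and returns the catalyst. The closest known reaction type is the amine-catalysed enantioselective Michael addition of aldehydes to ortho-quinone methides generated in situ from 2-(sulfonylalkyl)phenols, which ends in chroman-2-ols. The one ring is closed by 6-exo-trig attack of the C8a phenol oxygen on the aldehyde carbonyl (hemiacetalisation), and the anomeric centre formed there does not matter because that carbon becomes trigonal later. The stereocentre C2'' is set by the catalyst: the diphenyl(silyloxy)methyl group shields one face of the anti enamine, so the methide approaches from the open face and the (S)-catalyst should give R, by analogy with its Michael additions to nitroalkenes. The step needs enantioface selectivity at the enamine carbon and chemoselectivity for enamine capture over self-condensation of the methide; the first is catalyst-controlled, the second is helped by the C7 methoxy and C5 MOM-oxy donors, which make the methide longer-lived, by its slow release in a two-phase medium and by the excess of 8. The lactol form keeps the epimerisable alpha centre out of the free aldehyde until the next step.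

Step 8
Reactants: 11 (3R)-5-methoxy-7-(methoxymethoxy)-3-[3-methyl-3-(triethylsilyloxy)butyl]chroman-2-ol
Product: 13 2-[(2R)-2-(1-hydroxyethyl)-5-methyl-5-(triethylsilyloxy)hexyl]-3-methoxy-5-(methoxymethoxy)phenol (both carbinol epimers), via ring-opened magnesium phenoxide aldehyde 12 (not isolated)
Conditions: MeMgBr (3.5 equiv), THF, −20 → 0 °C; aq NH4Cl
Reagents that add atoms: methylmagnesium bromide, C[Mg]Br
Why: Grignard addition to a lactol, in which the first equivalent of MeMgBr deprotonates 11 and the resulting magnesium lactolate opens to the magnesium phenoxide aldehyde 12, whose carbonyl takes up MeMgBr faster than it is enolised, giving a carbinol mixture of no consequence and freeing the C8a phenol on work-up.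

Step 9
Reactants: 13 2-[(2R)-2-(1-hydroxyethyl)-5-methyl-5-(triethylsilyloxy)hexyl]-3-methoxy-5-(methoxymethoxy)phenol
Product: 14 (3R)-3-{[2-hydroxy-6-methoxy-4-(methoxymethoxy)phenyl]methyl}-6-methyl-6-(triethylsilyloxy)heptan-2-one
Conditions: Dess–Martin periodinane (1.3 equiv), NaHCO3, CH2Cl2, 0 °C
Reagents that add atoms: none
Why: Dess–Martin oxidation of the secondary alcohol under bicarbonate buffering is mild and non-basic so the adjacent stereocentre is kept; the phenol has its oxygen donors meta to the hydroxyl and is therefore not disposed to quinone formation.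

Step 10
Reactants: 14 (3R)-3-{[2-hydroxy-6-methoxy-4-(methoxymethoxy)phenyl]methyl}-6-methyl-6-(triethylsilyloxy)heptan-2-one
Product: 15 3-methoxy-5-(methoxymethoxy)-2-[(2R)-5-methyl-2-(prop-1-en-2-yl)-5-(triethylsilyloxy)hexyl]phenol
Conditions: Zn, CH2Br2, TiCl4 (reagent preformed in THF, −40 → 5 °C; 5 equiv), CH2Cl2, 0 °C → rt
Reagents that add atoms: dibromomethane, BrCBr
Why: Lombardo methylenation, a non-basic carbonyl methylenation chosen because it converts enolisable alpha-branched ketones without epimerisation and tolerates a free hydroxyl when used in excess.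

Step 11
Reactants: 15 3-methoxy-5-(methoxymethoxy)-2-[(2R)-5-methyl-2-(prop-1-en-2-yl)-5-(triethylsilyloxy)hexyl]phenol
Product: 17 2-hydroxy-4-methoxy-6-(methoxymethoxy)-3-[(2R)-5-methyl-2-(prop-1-en-2-yl)-5-(triethylsilyloxy)hexyl]benzaldehyde, via hydroxymethyl phenol 16 (not isolated)
Conditions: MgCl2, Et3N, (CH2O)n, MeCN, 75 °C
Reagents that add atoms: paraformaldehyde (as formaldehyde), C=O
Why: Magnesium-mediated ortho-formylation of a phenol (Casnati–Skattebøl reaction), in which the magnesium phenoxide delivers formaldehyde to C4a, the only free ortho position, to give 16, which a second formaldehyde oxidises to the aldehyde by hydride transfer.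

Step 12
Reactants: 17 2-hydroxy-4-methoxy-6-(methoxymethoxy)-3-[(2R)-5-methyl-2-(prop-1-en-2-yl)-5-(triethylsilyloxy)hexyl]benzaldehyde
Product: 18 2-(1-hydroxyprop-2-yn-1-yl)-5-methoxy-3-(methoxymethoxy)-6-[(2R)-5-methyl-2-(prop-1-en-2-yl)-5-(triethylsilyloxy)hexyl]phenol (both carbinol epimers)
Conditions: HC≡CMgBr (4 equiv), THF, 0 °C → rt; aq NH4Cl; used crude
Reagents that add atoms: ethynylmagnesium bromide, C#C[Mg]Br
Why: Grignard addition of an acetylide to the salicylaldehyde, present as its magnesium phenoxide, gives the propargylic alcohol, which is used crude because ortho-hydroxybenzylic alcohols on so electron-rich a ring ionise easily.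

Step 13
Reactants: 18 2-(1-hydroxyprop-2-yn-1-yl)-5-methoxy-3-(methoxymethoxy)-6-[(2R)-5-methyl-2-(prop-1-en-2-yl)-5-(triethylsilyloxy)hexyl]phenol
Product: 20 7-methoxy-5-(methoxymethoxy)-8-[(2R)-5-methyl-2-(prop-1-en-2-yl)-5-(triethylsilyloxy)hexyl]-4H-chromen-4-one, via ynone 19 (not isolated)
Conditions: MnO2 (excess), CH2Cl2, rt; filter; K2CO3 (0.3 equiv), acetone, rt
Reagents that add atoms: none
Why: MnO2 oxidation of the benzylic propargylic alcohol gives ynone 19, whose C8a phenoxide then adds to the unsubstituted alkyne terminus in a base-catalysed 6-endo-dig oxa-Michael cyclisation that closes the pyranone of ring C without any acid that could touch the MOM, TES or isopropenyl groups.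

Step 14
Reactants: 21 4-bromoresorcinol
Product: 22 1-bromo-2,4-bis(methoxymethoxy)benzene
Conditions: MOMCl (2.5 equiv), i-Pr2NEt, CH2Cl2, 0 °C → rt
Reagents that add atoms: chloromethyl methyl ether (MOMCl), COCCl
Why: Williamson-type acetal ether formation on both phenols.

Step 15
Reactants: 22 1-bromo-2,4-bis(methoxymethoxy)benzene
Product: 25 [2,4-bis(methoxymethoxy)phenyl]boronic acid, via aryllithium 23 (not isolated), via lithium triisopropoxyborate 24 (not isolated)
Conditions: n-BuLi (1.05 equiv), THF, −78 °C; B(OiPr)3, −78 °C → rt; aq NH4Cl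
Reagents that add atoms: triisopropyl borate, CC(C)OB(OC(C)C)OC(C)C; water, O
Why: Bromine–lithium exchange gives aryllithium 23, stabilised by chelation to the ortho MOM oxygen, which the borate traps as ate complex 24 before near-neutral hydrolysis that spares the acetals (borylation of an organolithium).

Step 16
Reactants: 20 7-methoxy-5-(methoxymethoxy)-8-[(2R)-5-methyl-2-(prop-1-en-2-yl)-5-(triethylsilyloxy)hexyl]-4H-chromen-4-one; 25 [2,4-bis(methoxymethoxy)phenyl]boronic acid
Product: 26 (2S)-2-[2,4-bis(methoxymethoxy)phenyl]-7-methoxy-5-(methoxymethoxy)-8-[(2R)-5-methyl-2-(prop-1-en-2-yl)-5-(triethylsilyloxy)hexyl]-2,3-dihydro-4H-chromen-4-one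
Conditions: [RhCl(C2H4)2]2 (3 mol %), (1S,4S)-2,5-diphenylbicyclo[2.2.2]octa-2,5-diene ((S,S)-Ph-bod*, 6.6 mol %), 25 (3 equiv, in portions), KOH (0.3 equiv, 1 M aq), toluene/H2O 10:1, 30–40 °C
Reagents that add atoms: none
Why: Rhodium-catalysed asymmetric 1,4-addition of an arylboronic acid to a chromone (Hayashi–Miyaura reaction), in which the aryl-rhodium species bound to the chiral diene inserts the C2=C3 bond from one enantioface, setting C2 under catalyst control with no influence expected from remote C2'', and protonolysis of the rhodium enolate gives the flavanone.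

Step 17
Reactants: 26 (2S)-2-[2,4-bis(methoxymethoxy)phenyl]-7-methoxy-5-(methoxymethoxy)-8-[(2R)-5-methyl-2-(prop-1-en-2-yl)-5-(triethylsilyloxy)hexyl]-2,3-dihydro-4H-chromen-4-one
Product: 27 (2S)-2-(2,4-dihydroxyphenyl)-5-hydroxy-8-[(2R)-5-hydroxy-5-methyl-2-(prop-1-en-2-yl)hexyl]-7-methoxy-2,3-dihydro-4H-chromen-4-one (target)
Conditions: aq HCl (3 M)/MeOH/THF 1:4:1, 0 °C → rt, warmed to 40 °C only if the ring B acetals lag
Reagents that add atoms: none
Why: Acid-catalysed solvolysis in methanol removes the three MOM acetals (the one on O5, peri to the carbonyl, fastest) and the tertiary TES ether in one operation, under conditions kept dilute and cool so that the isopropenyl group, the tertiary alcohol and C2 are not disturbed.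

**Compound list**

1 | 2,4-dihydroxy-6-methoxybenzaldehyde | COc1cc(O)cc(O)c1C=O | starting material
2 | 2-hydroxy-6-methoxy-4-(methoxymethoxy)benzaldehyde | COCOc1cc(O)c(C=O)c(OC)c1 | intermediate
3 | 2-(hydroxymethyl)-3-methoxy-5-(methoxymethoxy)phenol | COCOc1cc(O)c(CO)c(OC)c1 | intermediate
4 | 3-methoxy-5-(methoxymethoxy)-2-[(4-methylphenyl)sulfonylmethyl]phenol | Cc1ccc(cc1)S(=O)(=O)Cc1c(O)cc(OCOC)cc1OC | intermediate
5 | δ-valerolactone (oxan-2-one) | O=C1CCCCO1 | starting material
6 | 5-methylhexane-1,5-diol | CC(C)(O)CCCCO | intermediate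
7 | 5-methyl-1,5-bis(triethylsilyloxy)hexane | CC[Si](CC)(CC)OCCCCC(C)(C)O[Si](CC)(CC)CC | intermediate
8 | 5-methyl-5-(triethylsilyloxy)hexanal | O=CCCCC(C)(C)O[Si](CC)(CC)CC | intermediate
9 | 5-methoxy-3-(methoxymethoxy)-6-methylidenecyclohexa-2,4-dien-1-one (ortho-quinone methide, not isolated) | C=C1C(=O)C=C(OCOC)C=C1OC | intermediate
10 | (2R)-2-{[2-hydroxy-6-methoxy-4-(methoxymethoxy)phenyl]methyl}-5-methyl-5-(triethylsilyloxy)hexanal (not isolated) | O=C[C@H](CCC(C)(C)O[Si](CC)(CC)CC)Cc1c(O)cc(OCOC)cc1OC | intermediate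
11 | (3R)-5-methoxy-7-(methoxymethoxy)-3-[3-methyl-3-(triethylsilyloxy)butyl]chroman-2-ol (anomeric mixture) | CC[Si](CC)(CC)OC(C)(C)CC[C@@H]1Cc2c(OC)cc(OCOC)cc2OC1O | intermediate
12 | bromomagnesium 2-[(2R)-2-formyl-5-methyl-5-(triethylsilyloxy)hexyl]-3-methoxy-5-(methoxymethoxy)phenolate (not isolated) | O=C[C@H](CCC(C)(C)O[Si](CC)(CC)CC)Cc1c(O[Mg]Br)cc(OCOC)cc1OC | intermediate
13 | 2-[(2R)-2-(1-hydroxyethyl)-5-methyl-5-(triethylsilyloxy)hexyl]-3-methoxy-5-(methoxymethoxy)phenol (carbinol epimers) | CC(O)[C@H](CCC(C)(C)O[Si](CC)(CC)CC)Cc1c(O)cc(OCOC)cc1OC | intermediate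
14 | (3R)-3-{[2-hydroxy-6-methoxy-4-(methoxymethoxy)phenyl]methyl}-6-methyl-6-(triethylsilyloxy)heptan-2-one | CC(=O)[C@H](CCC(C)(C)O[Si](CC)(CC)CC)Cc1c(O)cc(OCOC)cc1OC | intermediate
15 | 3-methoxy-5-(methoxymethoxy)-2-[(2R)-5-methyl-2-(prop-1-en-2-yl)-5-(triethylsilyloxy)hexyl]phenol | C=C(C)[C@H](CCC(C)(C)O[Si](CC)(CC)CC)Cc1c(O)cc(OCOC)cc1OC | intermediate
16 | 2-(hydroxymethyl)-5-methoxy-3-(methoxymethoxy)-6-[(2R)-5-methyl-2-(prop-1-en-2-yl)-5-(triethylsilyloxy)hexyl]phenol (as magnesium salt, not isolated) | C=C(C)[C@H](CCC(C)(C)O[Si](CC)(CC)CC)Cc1c(OC)cc(OCOC)c(CO)c1O | intermediate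
17 | 2-hydroxy-4-methoxy-6-(methoxymethoxy)-3-[(2R)-5-methyl-2-(prop-1-en-2-yl)-5-(triethylsilyloxy)hexyl]benzaldehyde | C=C(C)[C@H](CCC(C)(C)O[Si](CC)(CC)CC)Cc1c(OC)cc(OCOC)c(C=O)c1O | intermediate
18 | 2-(1-hydroxyprop-2-yn-1-yl)-5-methoxy-3-(methoxymethoxy)-6-[(2R)-5-methyl-2-(prop-1-en-2-yl)-5-(triethylsilyloxy)hexyl]phenol (carbinol epimers) | C=C(C)[C@H](CCC(C)(C)O[Si](CC)(CC)CC)Cc1c(OC)cc(OCOC)c(C(O)C#C)c1O | intermediate
19 | 1-{2-hydroxy-4-methoxy-6-(methoxymethoxy)-3-[(2R)-5-methyl-2-(prop-1-en-2-yl)-5-(triethylsilyloxy)hexyl]phenyl}prop-2-yn-1-one (not isolated) | C=C(C)[C@H](CCC(C)(C)O[Si](CC)(CC)CC)Cc1c(OC)cc(OCOC)c(C(=O)C#C)c1O | intermediate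
20 | 7-methoxy-5-(methoxymethoxy)-8-[(2R)-5-methyl-2-(prop-1-en-2-yl)-5-(triethylsilyloxy)hexyl]-4H-chromen-4-one | C=C(C)[C@H](CCC(C)(C)O[Si](CC)(CC)CC)Cc1c(OC)cc(OCOC)c2c1OC=CC2=O | intermediate
21 | 4-bromoresorcinol (4-bromobenzene-1,3-diol) | Oc1ccc(Br)c(O)c1 | starting material
22 | 1-bromo-2,4-bis(methoxymethoxy)benzene | COCOc1ccc(Br)c(OCOC)c1 | intermediate
23 | [2,4-bis(methoxymethoxy)phenyl]lithium (not isolated) | [Li]c1ccc(OCOC)cc1OCOC | intermediate
24 | lithium [2,4-bis(methoxymethoxy)phenyl]tri(propan-2-yloxy)borate (not isolated) | [Li+].CC(C)O[B-](OC(C)C)(OC(C)C)c1ccc(OCOC)cc1OCOC | intermediate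
25 | [2,4-bis(methoxymethoxy)phenyl]boronic acid | COCOc1ccc(B(O)O)c(OCOC)c1 | intermediate
26 | (2S)-2-[2,4-bis(methoxymethoxy)phenyl]-7-methoxy-5-(methoxymethoxy)-8-[(2R)-5-methyl-2-(prop-1-en-2-yl)-5-(triethylsilyloxy)hexyl]-2,3-dihydro-4H-chromen-4-one | C=C(C)[C@H](CCC(C)(C)O[Si](CC)(CC)CC)Cc1c(OC)cc(OCOC)c2c1O[C@H](c1ccc(OCOC)cc1OCOC)CC2=O | intermediate
27 | (2S)-2-(2,4-dihydroxyphenyl)-5-hydroxy-8-[(2R)-5-hydroxy-5-methyl-2-(prop-1-en-2-yl)hexyl]-7-methoxy-2,3-dihydro-4H-chromen-4-one | C=C(C)[C@H](CCC(C)(C)O)Cc1c(OC)cc(O)c2c1O[C@H](c1ccc(O)cc1O)CC2=O | target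

**Totals**

Total step count: 17.
Longest linear sequence: 12 steps (1 → 2 → 3 → 4 → 11 → 13 → 14 → 15 → 17 → 18 → 20 → 26 → 27).

**Steps most likely to fail**

1. Step 7. The unsubstituted methide may condense with itself, or be re-captured by sulfinate or water, faster than the enamine attacks it. Facial discrimination may be incomplete, and C2'' may erode if the enamine re-forms from the open aldehyde. Fallback (azolium-enolate annulation, setting out from 8 and 4 and returning at 11): aldehyde 8 is alpha-chlorinated (N-chlorosuccinimide, DL-proline 10 mol %, CH2Cl2, 0 °C) to racemic 2-chloro-5-methyl-5-(triethylsilyloxy)hexanal F1. F1 and sulfone 4 are then combined with (5aS,10bR)-2-mesityl-5a,10b-dihydro-4H,6H-indeno[2,1-b][1,2,4]triazolo[4,3-d][1,4]oxazin-2-ium chloride (10 mol %, or its antipode, whichever gives 3R) and Cs2CO3 in toluene at rt. The carbene converts F1, with loss of chloride, into an azolium enolate that undergoes Michael addition and lactonisation with methide 9 to give (3R)-5-methoxy-7-(methoxymethoxy)-3-[3-methyl-3-(triethylsilyloxy)butyl]chroman-2-one F2. Reduction with i-Bu2AlH (CH2Cl2, −78 °C) gives lactol 11.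

2. Step 16. Protodeboronation of the ortho,para-dioxygenated boronic acid may outrun transmetalation. Insertion may be slow because of the ortho substituent on the aryl group and the substituents flanking the pyranone. Hydroxide may open the pyranone, or the product may racemise by retro-oxa-Michael opening. Fallback (aprotic arylzinc addition, setting out from 22 and 20 and returning at 26): bromide 22 is lithiated (n-BuLi, THF, −78 °C, via 23) and transmetalated with ZnCl2 to [2,4-bis(methoxymethoxy)phenyl]zinc chloride F3. F3 adds to chromone 20 with [RhCl((S)-binap)]2 (binap = 2,2'-bis(diphenylphosphino)-1,1'-binaphthyl; antipode chosen for 2S) and Me3SiCl in THF at 20 °C. This gives (2S)-2-[2,4-bis(methoxymethoxy)phenyl]-7-methoxy-5-(methoxymethoxy)-8-[(2R)-5-methyl-2-(prop-1-en-2-yl)-5-(triethylsilyloxy)hexyl]-4-(trimethylsilyloxy)-2H-chromene F4. No water or hydroxide is present, and the enolate is trapped as it forms. Brief treatment with aq NH4Cl in THF hydrolyses F4 to 26.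

3. Step 17. Acid may ionise the benzylic C2–O1 bond, which is activated by the ortho and para oxygens of ring B. This would lose the C2 configuration and allow re-closure onto the C5 oxygen. The isopropenyl group may also take up solvent in the Markovnikov sense or be captured by the tertiary alcohol to form an oxane. Fallback (silyl-transfer cleavage instead of protic solvolysis, setting out from 26 and returning at 27): Me3SiOTf and 2,2'-bipyridyl (CH2Cl2, 0 °C → rt) exchange each aryl MOM ether for a silyl ether. This gives (2S)-2-[2,4-bis(trimethylsilyloxy)phenyl]-7-methoxy-8-[(2R)-5-methyl-2-(prop-1-en-2-yl)-5-(triethylsilyloxy)hexyl]-5-(trimethylsilyloxy)-2,3-dihydro-4H-chromen-4-one F5. HF·pyridine buffered with pyridine (THF, 0 °C) then removes all four silyl groups to give 27.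

**Further compounds**

F1 | step 7 | 2-chloro-5-methyl-5-(triethylsilyloxy)hexanal (racemic) | O=CC(Cl)CCC(C)(C)O[Si](CC)(CC)CC
F2 | step 7 | (3R)-5-methoxy-7-(methoxymethoxy)-3-[3-methyl-3-(triethylsilyloxy)butyl]chroman-2-one | CC[Si](CC)(CC)OC(C)(C)CC[C@@H]1Cc2c(OC)cc(OCOC)cc2OC1=O
F3 | step 16 | [2,4-bis(methoxymethoxy)phenyl]zinc chloride | Cl[Zn]c1ccc(OCOC)cc1OCOC
F4 | step 16 | (2S)-2-[2,4-bis(methoxymethoxy)phenyl]-7-methoxy-5-(methoxymethoxy)-8-[(2R)-5-methyl-2-(prop-1-en-2-yl)-5-(triethylsilyloxy)hexyl]-4-(trimethylsilyloxy)-2H-chromene | C=C(C)[C@H](CCC(C)(C)O[Si](CC)(CC)CC)Cc1c(OC)cc(OCOC)c2c1O[C@H](c1ccc(OCOC)cc1OCOC)C=C2O[Si](C)(C)C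
F5 | step 17 | (2S)-2-[2,4-bis(trimethylsilyloxy)phenyl]-7-methoxy-8-[(2R)-5-methyl-2-(prop-1-en-2-yl)-5-(triethylsilyloxy)hexyl]-5-(trimethylsilyloxy)-2,3-dihydro-4H-chromen-4-one | C=C(C)[C@H](CCC(C)(C)O[Si](CC)(CC)CC)Cc1c(OC)cc(O[Si](C)(C)C)c2c1O[C@H](c1ccc(O[Si](C)(C)C)cc1O[Si](C)(C)C)CC2=O
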